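**Retrosynthetic overview**
1. Target 34 ⇐ 33 ⇐ 32: the six phenols are carried as benzyl ethers and the side-chain carbinol as a TBS ether, removed last.
2. Oxolane 32 ⇐ keto-lactol 30 (Et3SiH/BF3 reduction sets C5) ⇐ γ-lactone Weinreb amide 25 + 2 equiv of aryllithium 28 (both resorcinol rings in one operation).
3. Lactone 21 (→ 25) ⇐ imide 17 + aldehyde 5: intermolecular Evans syn-aldol (C2–C3 bond, sets C2 and C3), then lactonisation onto the methyl ester.
4. 17 ⇐ pentenoyl imide 4 + aldehyde 5: first Evans syn-aldol (sets C4 and the carbinol carbon); auxiliary → methyl ester; vinyl → CO2H → second auxiliary.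
5. Ring order: there is one ring only; it is closed as the γ-lactone (step 9) and converted into the oxolane (steps 13–14).

Assumption: the target is made as the open hydroxy ketone drawn; 30 and 33 may equilibrate with cyclic hemiketal forms, which does not change the route.

Abbreviations: Bn = benzyl, TBS = tert-butyldimethylsilyl. Oxolane numbering as in the target: O1, C2 (4-oxyphenyl), C3 (aroyl), C4 (CH(O)Ar), C5 (2,4-dioxyphenyl).

**Route**

Step 1
Reactants: 1 (R)-4-benzyloxazolidin-2-one; 2 pent-4-enoyl chloride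
Product: 4 (R)-4-benzyl-3-(pent-4-enoyl)oxazolidin-2-one, via N-lithio oxazolidinone 3 (not isolated)
Conditions: n-BuLi, THF, −78 °C; then 2, −78 to 0 °C
Reagents that add atoms: none
Why: N-acylation of the lithiated oxazolidinone by the acid chloride is fast and clean, and no stereocentre is formed.

Step 2
Reactants: 4 (R)-4-benzyl-3-(pent-4-enoyl)oxazolidin-2-one; 5 4-(benzyloxy)benzaldehyde
Product: 8 (R)-4-benzyl-3-[(2R)-2-{(R)-[4-(benzyloxy)phenyl](hydroxy)methyl}pent-4-enoyl]oxazolidin-2-one, via boron enolate 6 (not isolated), via boron aldolate 7 (not isolated)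
Conditions: n-Bu2BOTf, i-Pr2NEt, CH2Cl2, 0 °C; 5, −78 to 0 °C; then pH 7 buffer, MeOH, 30% H2O2, 0 °C
Reagents that add atoms: none
Why: Evans syn-aldol reaction: the (Z)-boron enolate adds through a Zimmerman–Traxler chair on the face opposite the auxiliary benzyl group, setting future C4 and the carbinol carbon as the (R,R)-syn pair.

Step 3
Reactants: 8 aldol imide
Product: 10 (2R)-2-{(R)-[4-(benzyloxy)phenyl](hydroxy)methyl}pent-4-enoic acid, via peroxy acid 9 (not isolated)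
Conditions: LiOH, 30% H2O2, THF/H2O (3:1), 0 °C; then aq. Na2SO3; HCl to pH 3
Reagents that add atoms: hydrogen peroxide, OO
Why: Lithium hydroperoxide cleaves the exocyclic imide carbonyl selectively (auxiliary hydrolysis) and sulfite reduces the peroxy acid, leaving both stereocentres untouched at 0 °C.

Step 4
Reactants: 10 hydroxy acid
Product: 11 methyl (2R)-2-{(R)-[4-(benzyloxy)phenyl](hydroxy)methyl}pent-4-enoate
Conditions: TMSCHN2, PhMe/MeOH (4:1), 0 °C to rt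
Reagents that add atoms: (trimethylsilyl)diazomethane, C[Si](C)(C)C=[N+]=[N-]
Why: Diazoalkane esterification is neutral, so neither retro-aldol cleavage nor epimerisation can occur.

Step 5
Reactants: 11 hydroxy ester
Product: 12 methyl (2R)-2-{(R)-[4-(benzyloxy)phenyl][(tert-butyldimethylsilyl)oxy]methyl}pent-4-enoate
Conditions: TBSOTf, 2,6-lutidine, CH2Cl2, −78 to 0 °C
Reagents that add atoms: tert-butyldimethylsilyl triflate, CC(C)(C)[Si](C)(C)OS(=O)(=O)C(F)(F)F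
Why: Silyl ether formation masks this carbinol to the end of the route and prevents it from lactonising once the second carboxyl is unveiled.

Step 6
Reactants: 12 silyl ether alkene
Product: 14 methyl (2R)-2-{(R)-[4-(benzyloxy)phenyl][(tert-butyldimethylsilyl)oxy]methyl}-4-oxobutanoate, via vicinal diol 13 (not isolated)
Conditions: OsO4 (2 mol %), NaIO4, 2,6-lutidine, dioxane/H2O (3:1), rt
Reagents that add atoms: osmium tetroxide, O=[Os](=O)(=O)=O (catalytic, re-formed by sodium periodate, [Na+].[O-]I(=O)(=O)=O)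
Why: Lemieux–Johnson oxidative cleavage (dihydroxylation then glycol cleavage) removes only the terminal alkene carbon and, unlike ozone, spares the electron-rich arenes.

Step 7
Reactants: 14 aldehyde
Product: 15 (3R)-3-{(R)-[4-(benzyloxy)phenyl][(tert-butyldimethylsilyl)oxy]methyl}-4-methoxy-4-oxobutanoic acid
Conditions: NaClO2, NaH2PO4, 2-methyl-2-butene, t-BuOH/H2O, 0 °C to rt
Reagents that add atoms: sodium chlorite, [Na+].[O-]Cl=O
Why: Pinnick oxidation is specific for the aldehyde, the alkene scavenger traps HOCl before it can chlorinate the arenes, and the buffered medium leaves the stereocentres and the silyl ether intact.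

Step 8
Reactants: 15 succinate half-acid; 1 (R)-4-benzyloxazolidin-2-one
Product: 17 methyl (2R)-4-[(R)-4-benzyl-2-oxooxazolidin-3-yl]-2-{(R)-[4-(benzyloxy)phenyl][(tert-butyldimethylsilyl)oxy]methyl}-4-oxobutanoate, via mixed pivalic anhydride 16 (not isolated)
Conditions: PivCl, Et3N, THF, −20 °C; then 1, LiCl, −20 °C to rt
Reagents that add atoms: none
Why: Mixed-anhydride N-acylation puts a second auxiliary on the unbranched carboxyl, so the next C–C bond formation is reagent-controlled.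

Step 9
Reactants: 17 imide ester; 5 4-(benzyloxy)benzaldehyde
Product: 21 (R)-4-benzyl-3-{[(2R,3R,4R)-2-[4-(benzyloxy)phenyl]-4-{(R)-[4-(benzyloxy)phenyl][(tert-butyldimethylsilyl)oxy]methyl}-5-oxooxolan-3-yl]carbonyl}oxazolidin-2-one, via boron enolate 18 (not isolated), via boron aldolate 19 (not isolated), via hydroxy ester 20 (not isolated)
Conditions: n-Bu2BOTf, i-Pr2NEt, CH2Cl2, 0 °C; 5, −78 to 0 °C; pH 7 buffer, MeOH, H2O2, 0 °C; then PPTS (cat.), PhMe, 40 °C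
Reagents that add atoms: none
Why: A second Evans syn-aldol reaction, in which only the CH2 next to the imide is enolised, sets C3 and C2 under auxiliary control, and lactonisation of the γ-hydroxy ester then gives the ring with C2-aryl trans to the C3 acyl group and C3/C4 cis.

Step 10
Reactants: 21 lactone imide
Product: 23 (2R,3R,4R)-2-[4-(benzyloxy)phenyl]-4-{(R)-[4-(benzyloxy)phenyl][(tert-butyldimethylsilyl)oxy]methyl}-5-oxooxolane-3-carboxylic acid, via peroxy acid 22 (not isolated)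
Conditions: LiOH, 30% H2O2, THF/H2O (3:1), 0 °C; then aq. Na2SO3; HCl to pH 3
Reagents that add atoms: hydrogen peroxide, OO
Why: Hydroperoxide hydrolysis of the imide again removes the auxiliary without epimerising C3, and any lactone opened by hydroxide re-closes on acidification.

Step 11
Reactants: 23 lactone acid
Product: 25 (2R,3R,4R)-2-[4-(benzyloxy)phenyl]-4-{(R)-[4-(benzyloxy)phenyl][(tert-butyldimethylsilyl)oxy]methyl}-N-methoxy-N-methyl-5-oxooxolane-3-carboxamide, via acid chloride 24 (not isolated)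
Conditions: 1-chloro-N,N,2-trimethylprop-1-en-1-amine, CH2Cl2, 0 °C to rt; then MeNH(OMe)·HCl, pyridine, 0 °C to rt
Reagents that add atoms: N,O-dimethylhydroxylamine hydrochloride, CNOC.Cl
Why: The acid chloride forms under neutral conditions (Ghosez reagent), so the benzylic silyl ether survives, and amidation gives the Weinreb amide needed for a clean ketone synthesis.

Step 12
Reactants: 26 4-bromobenzene-1,3-diol
Product: 27 2,4-bis(benzyloxy)-1-bromobenzene
Conditions: BnBr, K2CO3, DMF, 60 °C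
Reagents that add atoms: benzyl bromide, BrCc1ccccc1
Why: Williamson ether synthesis on both phenols proceeds without complication.

Step 13
Reactants: 25 lactone Weinreb amide; 27 2,4-bis(benzyloxy)-1-bromobenzene
Product: 30 [(2R,3R,4R)-5-[2,4-bis(benzyloxy)phenyl]-2-[4-(benzyloxy)phenyl]-4-{(R)-[4-(benzyloxy)phenyl][(tert-butyldimethylsilyl)oxy]methyl}-5-hydroxyoxolan-3-yl][2,4-bis(benzyloxy)phenyl]methanone (C5 anomers), via aryllithium 28 (not isolated), via dilithium bis-adduct 29 (not isolated)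
Conditions: 27 (2.4 equiv), n-BuLi (2.3 equiv), THF, −78 °C; then 25, −78 °C; sat. NH4Cl at −78 °C
Reagents that add atoms: none
Why: After bromine–lithium exchange, the Weinreb amide and the γ-lactone each accept exactly one aryllithium (nucleophilic acyl addition), because both tetrahedral adducts persist at −78 °C until the quench.

Step 14
Reactants: 30 keto-lactol
Product: 32 [(2R,3R,4S,5R)-5-[2,4-bis(benzyloxy)phenyl]-2-[4-(benzyloxy)phenyl]-4-{(R)-[4-(benzyloxy)phenyl][(tert-butyldimethylsilyl)oxy]methyl}oxolan-3-yl][2,4-bis(benzyloxy)phenyl]methanone (4S only because the silyl ether changes CIP priority), via oxocarbenium ion 31 (not isolated)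
Conditions: Et3SiH, BF3·OEt2, CH2Cl2, −78 to −40 °C; sat. NaHCO3 quench cold
Reagents that add atoms: none
Why: Ionic hydrogenation of the lactol: hydride adds to the cyclic oxocarbenium ion on the face anti to the C4 and C3 substituents, which puts the C5 aryl group cis to the C4 side chain, and the ketone is not reduced at this temperature.

Step 15
Reactants: 32 silyl ether ketone
Product: 33 [(2R,3R,4R,5R)-5-[2,4-bis(benzyloxy)phenyl]-2-[4-(benzyloxy)phenyl]-4-{(R)-[4-(benzyloxy)phenyl](hydroxy)methyl}oxolan-3-yl][2,4-bis(benzyloxy)phenyl]methanone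
Conditions: HF·pyridine, pyridine, THF, 0 °C to rt
Reagents that add atoms: none
Why: Buffered fluoride desilylation avoids the basic conditions that would epimerise C3 or open the ring by retro-oxa-Michael elimination.

Step 16
Reactants: 33 hexabenzyl ether
Product: 34 (2,4-dihydroxyphenyl)[(2R,3R,4R,5R)-5-(2,4-dihydroxyphenyl)-4-[(R)-hydroxy(4-hydroxyphenyl)methyl]-2-(4-hydroxyphenyl)oxolan-3-yl]methanone (target)
Conditions: H2 (1 atm), 10% Pd/C, EtOAc/THF, rt, stopped after uptake of 6 equiv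
Reagents that add atoms: none
Why: Hydrogenolysis of the six aryl benzyl ethers is much faster in neutral aprotic solvent than cleavage of the ring and carbinol benzylic C–O bonds or reduction of the aryl ketone.

**Compound list**

1 | (R)-4-benzyloxazolidin-2-one | O=C1N[C@H](Cc2ccccc2)CO1 | starting material
2 | pent-4-enoyl chloride | C=CCCC(=O)Cl | starting material
3 | N-lithio-(R)-4-benzyloxazolidin-2-one | [Li]N1[C@H](Cc2ccccc2)COC1=O | intermediate (not isolated)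
4 | (R)-4-benzyl-3-(pent-4-enoyl)oxazolidin-2-one | C=CCCC(=O)N1[C@H](Cc2ccccc2)COC1=O | intermediate
5 | 4-(benzyloxy)benzaldehyde | O=Cc1ccc(OCc2ccccc2)cc1 | starting material
6 | (Z)-dibutylboron enolate of 4 | CCCCB(CCCC)O/C(=C\CC=C)N1[C@H](Cc2ccccc2)COC1=O | intermediate (not isolated)
7 | O-dibutylboryl aldolate of 8 | O=C(N1[C@H](Cc2ccccc2)COC1=O)[C@H](CC=C)[C@@H](OB(CCCC)CCCC)c1ccc(OCc2ccccc2)cc1 | intermediate (not isolated)
8 | (R)-4-benzyl-3-[(2R)-2-{(R)-[4-(benzyloxy)phenyl](hydroxy)methyl}pent-4-enoyl]oxazolidin-2-one | O=C(N1[C@H](Cc2ccccc2)COC1=O)[C@H](CC=C)[C@@H](O)c1ccc(OCc2ccccc2)cc1 | intermediate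
9 | (2R)-2-{(R)-[4-(benzyloxy)phenyl](hydroxy)methyl}pent-4-eneperoxoic acid | OOC(=O)[C@H](CC=C)[C@@H](O)c1ccc(OCc2ccccc2)cc1 | intermediate (not isolated)
10 | (2R)-2-{(R)-[4-(benzyloxy)phenyl](hydroxy)methyl}pent-4-enoic acid | OC(=O)[C@H](CC=C)[C@@H](O)c1ccc(OCc2ccccc2)cc1 | intermediate
11 | methyl (2R)-2-{(R)-[4-(benzyloxy)phenyl](hydroxy)methyl}pent-4-enoate | COC(=O)[C@H](CC=C)[C@@H](O)c1ccc(OCc2ccccc2)cc1 | intermediate
12 | methyl (2R)-2-{(R)-[4-(benzyloxy)phenyl](TBSO)methyl}pent-4-enoate | COC(=O)[C@H](CC=C)[C@@H](O[Si](C)(C)C(C)(C)C)c1ccc(OCc2ccccc2)cc1 | intermediate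
13 | methyl (2R)-2-{(R)-[4-(benzyloxy)phenyl](TBSO)methyl}-4,5-dihydroxypentanoate (C4 epimers) | COC(=O)[C@H](CC(O)CO)[C@@H](O[Si](C)(C)C(C)(C)C)c1ccc(OCc2ccccc2)cc1 | intermediate (not isolated)
14 | methyl (2R)-2-{(R)-[4-(benzyloxy)phenyl](TBSO)methyl}-4-oxobutanoate | COC(=O)[C@H](CC=O)[C@@H](O[Si](C)(C)C(C)(C)C)c1ccc(OCc2ccccc2)cc1 | intermediate
15 | (3R)-3-{(R)-[4-(benzyloxy)phenyl](TBSO)methyl}-4-methoxy-4-oxobutanoic acid | COC(=O)[C@H](CC(=O)O)[C@@H](O[Si](C)(C)C(C)(C)C)c1ccc(OCc2ccccc2)cc1 | intermediate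
16 | mixed anhydride of 15 with pivalic acid | COC(=O)[C@H](CC(=O)OC(=O)C(C)(C)C)[C@@H](O[Si](C)(C)C(C)(C)C)c1ccc(OCc2ccccc2)cc1 | intermediate (not isolated)
17 | methyl (2R)-4-[(R)-4-benzyl-2-oxooxazolidin-3-yl]-2-{(R)-[4-(benzyloxy)phenyl](TBSO)methyl}-4-oxobutanoate | COC(=O)[C@H](CC(=O)N1[C@H](Cc2ccccc2)COC1=O)[C@@H](O[Si](C)(C)C(C)(C)C)c1ccc(OCc2ccccc2)cc1 | intermediate
18 | (Z)-dibutylboron enolate of 17 | COC(=O)[C@H](/C=C(\OB(CCCC)CCCC)N1[C@H](Cc2ccccc2)COC1=O)[C@@H](O[Si](C)(C)C(C)(C)C)c1ccc(OCc2ccccc2)cc1 | intermediate (not isolated)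
19 | O-dibutylboryl aldolate of 20 | O=C(N1[C@H](Cc2ccccc2)COC1=O)[C@H]([C@@H](C(=O)OC)[C@@H](O[Si](C)(C)C(C)(C)C)c1ccc(OCc2ccccc2)cc1)[C@@H](OB(CCCC)CCCC)c1ccc(OCc2ccccc2)cc1 | intermediate (not isolated)
20 | methyl (2R,3R,4R)-3-{[(R)-4-benzyl-2-oxooxazolidin-3-yl]carbonyl}-4-[4-(benzyloxy)phenyl]-2-{(R)-[4-(benzyloxy)phenyl](TBSO)methyl}-4-hydroxybutanoate | O=C(N1[C@H](Cc2ccccc2)COC1=O)[C@H]([C@@H](C(=O)OC)[C@@H](O[Si](C)(C)C(C)(C)C)c1ccc(OCc2ccccc2)cc1)[C@@H](O)c1ccc(OCc2ccccc2)cc1 | intermediate (not isolated)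
21 | (R)-4-benzyl-3-{[(2R,3R,4R)-2-[4-(benzyloxy)phenyl]-4-{(R)-[4-(benzyloxy)phenyl](TBSO)methyl}-5-oxooxolan-3-yl]carbonyl}oxazolidin-2-one | O=C1O[C@@H](c2ccc(OCc3ccccc3)cc2)[C@H](C(=O)N2[C@H](Cc3ccccc3)COC2=O)[C@@H]1[C@@H](O[Si](C)(C)C(C)(C)C)c1ccc(OCc2ccccc2)cc1 | intermediate
22 | (2R,3R,4R)-2-[4-(benzyloxy)phenyl]-4-{(R)-[4-(benzyloxy)phenyl](TBSO)methyl}-5-oxooxolane-3-carboperoxoic acid | O=C1O[C@@H](c2ccc(OCc3ccccc3)cc2)[C@H](C(=O)OO)[C@@H]1[C@@H](O[Si](C)(C)C(C)(C)C)c1ccc(OCc2ccccc2)cc1 | intermediate (not isolated)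
23 | (2R,3R,4R)-2-[4-(benzyloxy)phenyl]-4-{(R)-[4-(benzyloxy)phenyl](TBSO)methyl}-5-oxooxolane-3-carboxylic acid | O=C1O[C@@H](c2ccc(OCc3ccccc3)cc2)[C@H](C(=O)O)[C@@H]1[C@@H](O[Si](C)(C)C(C)(C)C)c1ccc(OCc2ccccc2)cc1 | intermediate
24 | acid chloride of 23 | O=C1O[C@@H](c2ccc(OCc3ccccc3)cc2)[C@H](C(=O)Cl)[C@@H]1[C@@H](O[Si](C)(C)C(C)(C)C)c1ccc(OCc2ccccc2)cc1 | intermediate (not isolated)
25 | (2R,3R,4R)-2-[4-(benzyloxy)phenyl]-4-{(R)-[4-(benzyloxy)phenyl](TBSO)methyl}-N-methoxy-N-methyl-5-oxooxolane-3-carboxamide | O=C1O[C@@H](c2ccc(OCc3ccccc3)cc2)[C@H](C(=O)N(C)OC)[C@@H]1[C@@H](O[Si](C)(C)C(C)(C)C)c1ccc(OCc2ccccc2)cc1 | intermediate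
26 | 4-bromobenzene-1,3-diol | Oc1ccc(Br)c(O)c1 | starting material
27 | 2,4-bis(benzyloxy)-1-bromobenzene | Brc1ccc(OCc2ccccc2)cc1OCc1ccccc1 | intermediate
28 | [2,4-bis(benzyloxy)phenyl]lithium | [Li]c1ccc(OCc2ccccc2)cc1OCc1ccccc1 | intermediate (not isolated)
29 | dilithium bis-adduct (lithium lactolate at C5 and lithium N-methoxy-N-methyl hemiaminal alkoxide at the C3 carbonyl carbon) | [Li]OC1(c2ccc(OCc3ccccc3)cc2OCc2ccccc2)O[C@@H](c2ccc(OCc3ccccc3)cc2)[C@H](C(O[Li])(N(C)OC)c2ccc(OCc3ccccc3)cc2OCc2ccccc2)[C@@H]1[C@@H](O[Si](C)(C)C(C)(C)C)c1ccc(OCc2ccccc2)cc1 | intermediate (not isolated)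
30 | [(2R,3R,4R)-5-[2,4-bis(benzyloxy)phenyl]-2-[4-(benzyloxy)phenyl]-4-{(R)-[4-(benzyloxy)phenyl](TBSO)methyl}-5-hydroxyoxolan-3-yl][2,4-bis(benzyloxy)phenyl]methanone (C5 anomers) | OC1(c2ccc(OCc3ccccc3)cc2OCc2ccccc2)O[C@@H](c2ccc(OCc3ccccc3)cc2)[C@H](C(=O)c2ccc(OCc3ccccc3)cc2OCc2ccccc2)[C@@H]1[C@@H](O[Si](C)(C)C(C)(C)C)c1ccc(OCc2ccccc2)cc1 | intermediate
31 | cyclic C5 oxocarbenium ion derived from 30 | [O+]1=C(c2ccc(OCc3ccccc3)cc2OCc2ccccc2)[C@@H]([C@@H](O[Si](C)(C)C(C)(C)C)c2ccc(OCc3ccccc3)cc2)[C@@H](C(=O)c2ccc(OCc3ccccc3)cc2OCc2ccccc2)[C@@H]1c1ccc(OCc2ccccc2)cc1 | intermediate (not isolated)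
32 | [(2R,3R,4S,5R)-5-[2,4-bis(benzyloxy)phenyl]-2-[4-(benzyloxy)phenyl]-4-{(R)-[4-(benzyloxy)phenyl](TBSO)methyl}oxolan-3-yl][2,4-bis(benzyloxy)phenyl]methanone | O=C(c1ccc(OCc2ccccc2)cc1OCc1ccccc1)[C@@H]1[C@H]([C@@H](O[Si](C)(C)C(C)(C)C)c2ccc(OCc3ccccc3)cc2)[C@H](c2ccc(OCc3ccccc3)cc2OCc2ccccc2)O[C@H]1c1ccc(OCc2ccccc2)cc1 | intermediate
33 | [(2R,3R,4R,5R)-5-[2,4-bis(benzyloxy)phenyl]-2-[4-(benzyloxy)phenyl]-4-{(R)-[4-(benzyloxy)phenyl](hydroxy)methyl}oxolan-3-yl][2,4-bis(benzyloxy)phenyl]methanone | O=C(c1ccc(OCc2ccccc2)cc1OCc1ccccc1)[C@@H]1[C@H]([C@@H](O)c2ccc(OCc3ccccc3)cc2)[C@H](c2ccc(OCc3ccccc3)cc2OCc2ccccc2)O[C@H]1c1ccc(OCc2ccccc2)cc1 | intermediate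
34 | (2,4-dihydroxyphenyl)[(2R,3R,4R,5R)-5-(2,4-dihydroxyphenyl)-4-[(R)-hydroxy(4-hydroxyphenyl)methyl]-2-(4-hydroxyphenyl)oxolan-3-yl]methanone | O=C(c1ccc(O)cc1O)[C@@H]1[C@H]([C@@H](O)c2ccc(O)cc2)[C@H](c2ccc(O)cc2O)O[C@H]1c1ccc(O)cc1 | target

**Totals and risks**

Total step count: 16. Longest linear sequence: 15 steps (steps 1–11 and 13–16; step 12 is a one-step side branch).

The three steps most likely to fail:

Step 9 (second aldol and lactonisation). The enolate is β-branched and hindered, the substrate stereocentre may be mismatched with the auxiliary, and ring closure to the 3,4-cis lactone may be slow. The fallback sets out from acid 15 and comes back at Weinreb amide 25. Acid 15 is coupled with (R)-4-benzylthiazolidine-2-thione (EDC·HCl, DMAP, CH2Cl2) to give the N-acylthiazolidinethione F1. A titanium-mediated syn-aldol addition to aldehyde 5 (TiCl4, i-Pr2NEt, NMP, CH2Cl2, −78 to 0 °C), which is more reactive than the boron variant and has the same facial sense, gives the hydroxy ester F2. This closes (PPTS, PhMe) to the thioimide lactone F3. The thiazolidinethione is displaced directly by MeNH(OMe)·HCl/imidazole in CH2Cl2 at rt, which gives 25 and makes steps 10 and 11 unnecessary.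

Step 13 (double aryllithium addition). The Weinreb amide is flanked by two substituents and may not react at −78 °C, while warming risks over-addition at the lactone; the ketone formed here also has to survive step 14. The fallback sets out from acid 23 and comes back at ketone 32. Acid 23 is treated with 3.3 equiv of aryllithium 28 at −78 °C (one equivalent only deprotonates the acid and the carboxylate is inert) to give the lactol acid F4. Et3SiH/BF3·OEt2 at −78 °C reduces it, with no ketone present, to the oxolane acid F5. The Ghosez reagent converts this into the acid chloride F6, and MeNH(OMe)·HCl/pyridine gives the oxolane Weinreb amide F7. A single addition of aryllithium 28, which can now be warmed to 0 °C, gives 32.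

Step 16 (global hydrogenolysis). The free p-oxybenzylic carbinol and the benzylic ring C–O bonds may be hydrogenolysed. The fallback sets out from 32 and comes back at target 34. Compound 32 is hydrogenolysed first (H2, Pd/C, EtOAc/THF) while the side-chain carbinol is still silylated, which shields that C–O bond and blocks hemiketal formation, giving the hexaphenol silyl ether F8. HF·pyridine/pyridine in THF then removes the silyl group to give 34.

**Further compounds**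

F1 | step 9 | methyl (2R)-4-[(R)-4-benzyl-2-thioxothiazolidin-3-yl]-2-{(R)-[4-(benzyloxy)phenyl](TBSO)methyl}-4-oxobutanoate | COC(=O)[C@H](CC(=O)N1[C@H](Cc2ccccc2)CSC1=S)[C@@H](O[Si](C)(C)C(C)(C)C)c1ccc(OCc2ccccc2)cc1
F2 | step 9 | methyl (2R,3R,4R)-3-{[(R)-4-benzyl-2-thioxothiazolidin-3-yl]carbonyl}-4-[4-(benzyloxy)phenyl]-2-{(R)-[4-(benzyloxy)phenyl](TBSO)methyl}-4-hydroxybutanoate | O=C(N1[C@H](Cc2ccccc2)CSC1=S)[C@H]([C@@H](C(=O)OC)[C@@H](O[Si](C)(C)C(C)(C)C)c1ccc(OCc2ccccc2)cc1)[C@@H](O)c1ccc(OCc2ccccc2)cc1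
F3 | step 9 | (3R,4R,5R)-4-{[(R)-4-benzyl-2-thioxothiazolidin-3-yl]carbonyl}-5-[4-(benzyloxy)phenyl]-3-{(R)-[4-(benzyloxy)phenyl](TBSO)methyl}oxolan-2-one | O=C1O[C@@H](c2ccc(OCc3ccccc3)cc2)[C@H](C(=O)N2[C@H](Cc3ccccc3)CSC2=S)[C@@H]1[C@@H](O[Si](C)(C)C(C)(C)C)c1ccc(OCc2ccccc2)cc1
F4 | step 13 | (2R,3R,4R)-5-[2,4-bis(benzyloxy)phenyl]-2-[4-(benzyloxy)phenyl]-4-{(R)-[4-(benzyloxy)phenyl](TBSO)methyl}-5-hydroxyoxolane-3-carboxylic acid (C5 anomers) | OC1(c2ccc(OCc3ccccc3)cc2OCc2ccccc2)O[C@@H](c2ccc(OCc3ccccc3)cc2)[C@H](C(=O)O)[C@@H]1[C@@H](O[Si](C)(C)C(C)(C)C)c1ccc(OCc2ccccc2)cc1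
F5 | step 13 | (2R,3R,4S,5R)-5-[2,4-bis(benzyloxy)phenyl]-2-[4-(benzyloxy)phenyl]-4-{(R)-[4-(benzyloxy)phenyl](TBSO)methyl}oxolane-3-carboxylic acid | OC(=O)[C@@H]1[C@H]([C@@H](O[Si](C)(C)C(C)(C)C)c2ccc(OCc3ccccc3)cc2)[C@H](c2ccc(OCc3ccccc3)cc2OCc2ccccc2)O[C@H]1c1ccc(OCc2ccccc2)cc1
F6 | step 13 | acid chloride of F5 | ClC(=O)[C@@H]1[C@H]([C@@H](O[Si](C)(C)C(C)(C)C)c2ccc(OCc3ccccc3)cc2)[C@H](c2ccc(OCc3ccccc3)cc2OCc2ccccc2)O[C@H]1c1ccc(OCc2ccccc2)cc1
F7 | step 13 | (2R,3R,4S,5R)-5-[2,4-bis(benzyloxy)phenyl]-2-[4-(benzyloxy)phenyl]-4-{(R)-[4-(benzyloxy)phenyl](TBSO)methyl}-N-methoxy-N-methyloxolane-3-carboxamide | CON(C)C(=O)[C@@H]1[C@H]([C@@H](O[Si](C)(C)C(C)(C)C)c2ccc(OCc3ccccc3)cc2)[C@H](c2ccc(OCc3ccccc3)cc2OCc2ccccc2)O[C@H]1c1ccc(OCc2ccccc2)cc1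
F8 | step 16 | (2,4-dihydroxyphenyl)[(2R,3R,4S,5R)-5-(2,4-dihydroxyphenyl)-2-(4-hydroxyphenyl)-4-{(R)-(4-hydroxyphenyl)[(tert-butyldimethylsilyl)oxy]methyl}oxolan-3-yl]methanone | O=C(c1ccc(O)cc1O)[C@@H]1[C@H]([C@@H](O[Si](C)(C)C(C)(C)C)c2ccc(O)cc2)[C@H](c2ccc(O)cc2O)O[C@H]1c1ccc(O)cc1
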